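The naphthazarin core is cut at C1–C8a and C4–C4a. The fusion bond C4a–C8a, flanked by the oxygen-bearing C5 and C8 of the benzenoid ring, is a latent symmetrical 3,6-dimethoxybenzyne. C1–C2(C1')–C3–C4 of the quinone ring, oxygenated at both ends, is a 3-substituted furan. One aryne–furan [4+2] cycloaddition therefore builds the whole bicyclic carbon skeleton as a 1,4-epoxide, which later unfolds to the 1,4-quinone. The furan partner is the silyl ether of an (R)-3-furyl carbinol that already carries the prenyl chain and the only lasting stereocentre, set by allylboration of furan-3-carbaldehyde. The butanoate and the free peri-hydroxyls are introduced at the end.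

Key step: step 4

Assumption: "butylshikonin" is read as the butanoate (butyryl) ester of (R)-shikonin, as the SMILES shows; naphthalene numbering (C1–C8a, side-chain carbon C1') is used throughout.

Remark: the cycloaddition of step 4 should give both bridgehead diastereomers of the adduct. They are not separated, number 8 stands for this pair, and its name and SMILES show the (1S,4R) member; the other member is the (1R,4S) bridgehead epimer with the same (1R) side chain.

Step 1
Reactants: 1 furan-3-carbaldehyde
Product: 2 (1R)-1-(furan-3-yl)but-3-en-1-ol
Conditions: (+)-B-allyldiisopinocampheylborane, derived from (−)-α-pinene (1.2 equiv, pentane solution), Et2O, −78 °C; then NaOH, H2O2, 0 °C → rt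
Reagents that add atoms: B-allyldiisopinocampheylborane from (−)-α-pinene, C=CCB([C@H]1C[C@H]2C[C@@H]([C@@H]1C)C2(C)C)[C@H]1C[C@H]2C[C@@H]([C@@H]1C)C2(C)C
Why: Brown asymmetric allylboration through a closed six-membered chair transition state, in which the isopinocampheyl groups derived from (−)-α-pinene direct the allyl group to the Re face of the aldehyde and so should set the (R)-carbinol; heteroaryl aldehydes are standard substrates for this reagent.

Step 2
Reactants: 2 (1R)-1-(furan-3-yl)but-3-en-1-ol
Product: 3 tert-butyl{[(1R)-1-(furan-3-yl)but-3-en-1-yl]oxy}dimethylsilane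
Conditions: TBSCl, imidazole, DMF, rt
Reagents that add atoms: tert-butyldimethylsilyl chloride, CC(C)(C)[Si](C)(C)Cl
Why: Imidazole-promoted silylation of a secondary alcohol, which only touches the O–H bond and so leaves the stereocentre as set.

Step 3
Reactants: 3 tert-butyl{[(1R)-1-(furan-3-yl)but-3-en-1-yl]oxy}dimethylsilane
Product: 4 tert-butyl{[(1R)-1-(furan-3-yl)-4-methylpent-3-en-1-yl]oxy}dimethylsilane
Conditions: 2-methyl-2-butene (large excess), second-generation Grubbs catalyst RuCl2(=CHPh)(PCy3)(H2IMes) (3 mol%), CH2Cl2, 40 °C
Reagents that add atoms: 2-methyl-2-butene, CC=C(C)C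
Why: Olefin cross-metathesis of a terminal alkene with excess 2-methyl-2-butene is a standard way to a prenyl-type trisubstituted alkene; propene escapes, the aromatic furan and the silyl ether are inert, and the stereocentre is not involved.

Step 4
Reactants: 4 tert-butyl{[(1R)-1-(furan-3-yl)-4-methylpent-3-en-1-yl]oxy}dimethylsilane; 5 2-bromo-1,4-dimethoxybenzene
Product: 8 tert-butyl({(1R)-1-[(1S,4R)-5,8-dimethoxy-1,4-dihydro-1,4-epoxynaphthalen-2-yl]-4-methylpent-3-en-1-yl}oxy)dimethylsilane, via aryllithium 6 (not isolated), via aryne 7 (not isolated)
Conditions: 5 (2.0 equiv), LiN(iPr)2 (LDA, 2.2 equiv, slow addition), THF, −78 °C → rt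
Reagents that add atoms: none
Why: LiN(iPr)2 should remove the ring proton of 5 that lies between bromine and methoxy (directed ortho-lithiation) to give 6, which loses LiBr on warming to the symmetrical aryne 7. The aryne then adds across C2 and C5 of the furan in a concerted suprafacial [4+2] cycloaddition, the well-established Diels–Alder trapping of arynes by furans, forming C1–C8a and C4–C4a together. The six-membered ring C1–C2–C3–C4–C4a–C8a is thus closed by an intermolecular annulation that joins both diene termini to the aryne, the furan oxygen remaining as the 1,4-bridge. The bridgehead centres C1 and C4 are fixed relative to each other by the bridge, but the remote carbinol centre gives no useful facial bias, so the (1S,4R) adduct 8 and its (1R,4S) bridgehead epimer should both form and are carried on together, since aromatisation later removes both centres. Regiochemistry needs no control because the aryne is symmetrical, and the step needs only chemoselectivity for the furan diene over the amide base, diisopropylamine, 6 and the prenyl alkene, which rests on the high diene reactivity of furan, low temperature, slow base addition and an excess of the cheap aryne source. The carbinol is a silyl ether with no acidic hydrogen and no activated leaving group under cold basic conditions and should pass unchanged.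

Step 5
Reactants: 8 tert-butyl({(1R)-1-[(1S,4R)-5,8-dimethoxy-1,4-dihydro-1,4-epoxynaphthalen-2-yl]-4-methylpent-3-en-1-yl}oxy)dimethylsilane (both bridgehead diastereomers, unseparated)
Product: 11 2-[(1R)-1-(tert-butyldimethylsilyloxy)-4-methylpent-3-en-1-yl]-5,8-dimethoxynaphthalene-1,4-dione, via 2-substituted 1-naphthol 9 (not isolated), via 3-substituted 1-naphthol 10 (not isolated)
Conditions: CF3CO2H (0.2 equiv), CH2Cl2, 0 °C; concentrate; then pyridine (0.5 equiv), DMF, Co(salen) (salcomine, C16H14CoN2O2, divalent cobalt, 0.2 equiv), O2 (1 atm), rt
Reagents that add atoms: dioxygen, O=O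
Why: Acid-catalysed isomerisation of a 1,4-epoxy-1,4-dihydronaphthalene to 1-naphthols (ionisation of one bridge C–O bond to a benzylic allylic cation, then hydride shift and enolisation to the arene) followed by cobalt–salen/dioxygen oxidation of the phenol at its free para position, so that both naphthol regioisomers and both bridgehead diastereomers converge on one quinone while catalytic acid in an aprotic solvent leaves the silyl ether in place.

Step 6
Reactants: 11 2-[(1R)-1-(tert-butyldimethylsilyloxy)-4-methylpent-3-en-1-yl]-5,8-dimethoxynaphthalene-1,4-dione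
Product: 12 2-[(1R)-1-hydroxy-4-methylpent-3-en-1-yl]-5,8-dimethoxynaphthalene-1,4-dione
Conditions: HF·pyridine, pyridine, THF, 0 °C → rt
Reagents that add atoms: none
Why: Fluoride-induced desilylation under weakly acidic, pyridine-buffered conditions, chosen because quinones do not tolerate basic fluoride sources; the C–O bond at the stereocentre is not touched.

Step 7
Reactants: 12 2-[(1R)-1-hydroxy-4-methylpent-3-en-1-yl]-5,8-dimethoxynaphthalene-1,4-dione; 13 butanoic anhydride
Product: 14 (1R)-1-(5,8-dimethoxy-1,4-dioxo-1,4-dihydronaphthalen-2-yl)-4-methylpent-3-en-1-yl butanoate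
Conditions: pyridine, DMAP (0.1 equiv), CH2Cl2, 0 °C → rt
Reagents that add atoms: none
Why: DMAP-catalysed acyl transfer from the anhydride to the only free hydroxyl in the molecule, with retention because only the O–H bond reacts and no phenol competes at this stage.

Step 8
Reactants: 14 (1R)-1-(5,8-dimethoxy-1,4-dioxo-1,4-dihydronaphthalen-2-yl)-4-methylpent-3-en-1-yl butanoate
Product: 16 (1R)-1-(5,8-dihydroxy-1,4-dioxo-1,4-dihydronaphthalen-2-yl)-4-methylpent-3-en-1-yl butanoate (butyrylshikonin), via naphthodiquinone 15 (not isolated)
Conditions: AgO (divalent silver oxide, 4 equiv), 6 M HNO3, 1,4-dioxane, rt, 5–10 min; then aq. Na2S2O4, rt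
Reagents that add atoms: water, O
Why: Oxidative demethylation, a known way from 5,8-dimethoxy-1,4-naphthoquinones with 1'-acyloxyalkyl chains to naphthazarins: water attacks the oxidised dimethoxy ring at the ipso carbons, methanol is released to give the diquinone, and two-electron reduction by dithionite returns the naphthazarin, while the short contact time should spare ester and alkene and the stereocentre on an electron-poor ring cannot ionise.

**Compound list**

1 | furan-3-carbaldehyde | O=Cc1ccoc1 | starting material
2 | (1R)-1-(furan-3-yl)but-3-en-1-ol | O[C@H](CC=C)c1ccoc1 | intermediate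
3 | tert-butyl{[(1R)-1-(furan-3-yl)but-3-en-1-yl]oxy}dimethylsilane | CC(C)(C)[Si](C)(C)O[C@H](CC=C)c1ccoc1 | intermediate
4 | tert-butyl{[(1R)-1-(furan-3-yl)-4-methylpent-3-en-1-yl]oxy}dimethylsilane | CC(C)(C)[Si](C)(C)O[C@H](CC=C(C)C)c1ccoc1 | intermediate
5 | 2-bromo-1,4-dimethoxybenzene | COc1ccc(OC)c(Br)c1 | starting material
6 | (2-bromo-3,6-dimethoxyphenyl)lithium | [Li]c1c(Br)c(OC)ccc1OC | intermediate (not isolated)
7 | 3,6-dimethoxybenzyne (1,4-dimethoxy-2,3-didehydrobenzene) | COC1=CC=C(OC)C#C1 | intermediate (not isolated)
8 | tert-butyl({(1R)-1-[(1S,4R)-5,8-dimethoxy-1,4-dihydro-1,4-epoxynaphthalen-2-yl]-4-methylpent-3-en-1-yl}oxy)dimethylsilane; (1S,4R) member shown, formed and carried on together with its (1R,4S) bridgehead epimer | CC(C)(C)[Si](C)(C)O[C@H](CC=C(C)C)C1=C[C@H]2O[C@@H]1c1c(OC)ccc(OC)c12 | intermediate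
9 | 2-[(1R)-1-(tert-butyldimethylsilyloxy)-4-methylpent-3-en-1-yl]-5,8-dimethoxynaphthalen-1-ol | CC(C)(C)[Si](C)(C)O[C@H](CC=C(C)C)c1ccc2c(OC)ccc(OC)c2c1O | intermediate (not isolated)
10 | 3-[(1R)-1-(tert-butyldimethylsilyloxy)-4-methylpent-3-en-1-yl]-5,8-dimethoxynaphthalen-1-ol | CC(C)(C)[Si](C)(C)O[C@H](CC=C(C)C)c1cc(O)c2c(OC)ccc(OC)c2c1 | intermediate (not isolated)
11 | 2-[(1R)-1-(tert-butyldimethylsilyloxy)-4-methylpent-3-en-1-yl]-5,8-dimethoxynaphthalene-1,4-dione | CC(C)(C)[Si](C)(C)O[C@H](CC=C(C)C)C1=CC(=O)c2c(OC)ccc(OC)c2C1=O | intermediate
12 | 2-[(1R)-1-hydroxy-4-methylpent-3-en-1-yl]-5,8-dimethoxynaphthalene-1,4-dione | O[C@H](CC=C(C)C)C1=CC(=O)c2c(OC)ccc(OC)c2C1=O | intermediate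
13 | butanoic anhydride | CCCC(=O)OC(=O)CCC | starting material
14 | (1R)-1-(5,8-dimethoxy-1,4-dioxo-1,4-dihydronaphthalen-2-yl)-4-methylpent-3-en-1-yl butanoate | CCCC(=O)O[C@H](CC=C(C)C)C1=CC(=O)c2c(OC)ccc(OC)c2C1=O | intermediate
15 | (1R)-4-methyl-1-(1,4,5,8-tetraoxo-1,4,5,8-tetrahydronaphthalen-2-yl)pent-3-en-1-yl butanoate | CCCC(=O)O[C@H](CC=C(C)C)C1=CC(=O)C2=C(C1=O)C(=O)C=CC2=O | intermediate (not isolated)
16 | (1R)-1-(5,8-dihydroxy-1,4-dioxo-1,4-dihydronaphthalen-2-yl)-4-methylpent-3-en-1-yl butanoate (butyrylshikonin) | CCCC(=O)O[C@H](CC=C(C)C)C1=CC(=O)c2c(O)ccc(O)c2C1=O | target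

**Total step count:** 8. **Longest linear sequence:** 8 (steps 1–8; compounds 5 and 13 are bought).

**Steps most likely to fail**

Step 4. The aryne may be consumed by the amide base, by diisopropylamine or by aryllithium 6 faster than by the hindered, stoichiometric furan, or the furan may be metalated next to its oxygen. The fallback changes the way the aryne is made from deprotonation to halogen–metal exchange, so that no amine or amide is present during the cycloaddition. It sets out from 5: ortho-lithiation with LiN(iPr)2 at −78 °C and an iodine quench should give 2-bromo-3-iodo-1,4-dimethoxybenzene F1, which is isolated. Slow addition of n-BuLi to F1 and 4 in toluene at −78 °C, then warming, should trigger iodine–lithium exchange, loss of LiBr and the same cycloaddition. The detour comes back to the route at 8, again as the pair of bridgehead diastereomers.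

Step 5. The proton acid may ionise the carbinol carbon or strip the silyl group once the electron-rich naphthol with an ortho benzylic ether has formed, and the cobalt-mediated oxidation may attack the hindered naphthol 10 at the ortho instead of the para position. The fallback sets out from 8 (both bridgehead diastereomers) and opens the bridge without a proton acid. Catalytic [Rh(CO)2Cl]2 (monovalent rhodium) in toluene at 50 °C should isomerise the strained allylic ether through C–O insertion and β-hydride elimination. The naphthols 9 and 10 are then isolated and oxidised separately with Fremy's salt, (KO3S)2NO, in buffered aqueous acetone. The detour comes back at 11 and makes no compound outside the list (F0).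

Step 8. The strongly oxidising acidic medium may degrade the prenyl alkene or hydrolyse the ester before both methyl ethers are gone, or the demethylation may stop after one ether. The fallback sets out from 11 and cleaves the ethers without oxidation, before the ester is in place. BCl3 in CH2Cl2 at −78 °C (chelation-directed cleavage of methyl ethers peri to the quinone carbonyls) should give 2-[(1R)-1-(tert-butyldimethylsilyloxy)-4-methylpent-3-en-1-yl]-5,8-dihydroxynaphthalene-1,4-dione F2. HF·pyridine then frees (R)-shikonin F3. Acylation with 13, pyridine and catalytic DMAP at 0 °C should reach only the side-chain hydroxyl, the peri hydroxyls being held in hydrogen bonds to the quinone carbonyls, and comes back at 16.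

**Further compounds**

F1 | step 4 | 2-bromo-3-iodo-1,4-dimethoxybenzene | COc1ccc(OC)c(I)c1Br
F0 | step 5 | none | none
F2 | step 8 | 2-[(1R)-1-(tert-butyldimethylsilyloxy)-4-methylpent-3-en-1-yl]-5,8-dihydroxynaphthalene-1,4-dione | CC(C)(C)[Si](C)(C)O[C@H](CC=C(C)C)C1=CC(=O)c2c(O)ccc(O)c2C1=O
F3 | step 8 | (R)-shikonin, 5,8-dihydroxy-2-[(1R)-1-hydroxy-4-methylpent-3-en-1-yl]naphthalene-1,4-dione | O[C@H](CC=C(C)C)C1=CC(=O)c2c(O)ccc(O)c2C1=O
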